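## Retrosynthetic overview

1. Feature: 29 is a 3,4-seco-abietane. Ring A is missing, so the isopropenyl carbon C4 on C5 has no tie to C3. The two bonds flanking C5–C10, namely C4–C5 and C9–C10 (ring B to ring C), can therefore be made across a C5=C10 alkene with an untethered two-carbon electrophile.
2. 29 ⇒ 11,14-para-quinone 28 ⇒ trimethyl ether acid 27 (C11 and C14 carry the only para pair of OMe groups, so the C12 OMe stays) ⇒ C7 ketone 24 ⇒ isopropenyl tetralin 22 ⇒ acetyl tetralin 18, by a methylenation that also resolves.
3. 18 ⇒ E-alkene pivalate 15 + acetyl chloride 16: the acylium ion adds at C5 and arene carbon C9 captures C10.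
4. 15 ⇒ Johnson–Claisen (C1–C3, E geometry), isopropenyl Grignard (C10, C20), Heck reaction with allyl alcohol (C5–C7), and aryl iodide 6 from 1,2,4-trimethoxybenzene 1.
5. Ring order: ring C is bought with 1, ring B is the only ring formed (step 9), and ring A is never built.

Key step: step 9

Remark on numbering: abietane numbers are used. C10 is the quaternary benzylic carbon carrying methyl C20 and the chain C1–C2–C3. C5 is the CH bearing C4, C6 is CH2, and C7 is the benzylic carbon. The arene is C8 (on C7), C9 (on C10), C11, C12, C13 (isopropyl) and C14.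

Remark on the chemistry: 17 and 18 are racemic, and their SMILES show the enantiomer carried on after step 10. Sulfoximine 19 and Grignard solution 9 are taken as purchasable reagents.

## Route

Step 1
Reactants: 1 1,2,4-trimethoxybenzene; 2 acetone
Product: 4 2-(2,3,6-trimethoxyphenyl)propan-2-ol, via 2,3,6-trimethoxyphenyllithium 3 (not isolated)
Conditions: n-BuLi, THF, 0 °C to rt; then acetone, −78 °C to rt; H2O
Reagents that add atoms: acetone 2, CC(C)=O
Why: Directed ortho-metalation removes the proton flanked by two methoxy groups (future C13), and the aryllithium adds 1,2 to acetone.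

Step 2
Reactants: 4 2-(2,3,6-trimethoxyphenyl)propan-2-ol
Product: 5 3-isopropyl-1,2,4-trimethoxybenzene
Conditions: Et3SiH, CF3CO2H, CH2Cl2, 0 °C to rt
Reagents that add atoms: none
Why: Ionic hydrogenation: the acid ionises the tertiary benzylic alcohol, which two ortho oxygens assist, and the silane delivers hydride to the cation.

Step 3
Reactants: 5 3-isopropyl-1,2,4-trimethoxybenzene
Product: 6 1-iodo-3-isopropyl-2,4,5-trimethoxybenzene
Conditions: NIS, CF3CO2H (cat.), MeCN, 0 °C to rt
Reagents that add atoms: N-iodosuccinimide, O=C1CCC(=O)N1I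
Why: Electrophilic aromatic iodination should enter at C8 (para to the C12 OMe and ortho to the C14 OMe) rather than at C9 (one ortho OMe only), and the iodide is preferred to the bromide because this electron-rich, ortho-substituted ring would add slowly to zerovalent palladium.

Step 4
Reactants: 6 1-iodo-3-isopropyl-2,4,5-trimethoxybenzene; 7 allyl alcohol
Product: 8 3-(3-isopropyl-2,4,5-trimethoxyphenyl)propanal
Conditions: Pd(OAc)2 (cat.), Bu4NCl, NaHCO3, DMF, 45 °C
Reagents that add atoms: allyl alcohol 7, C=CCO
Why: Jeffery–Heck arylation of allyl alcohol: insertion at the terminal carbon, β-hydride elimination towards the carbinol and tautomerisation of the enol give the saturated aldehyde carrying C7, C6 and C5.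

Step 5
Reactants: 8 3-(3-isopropyl-2,4,5-trimethoxyphenyl)propanal; 9 isopropenylmagnesium bromide
Product: 10 (±)-5-(3-isopropyl-2,4,5-trimethoxyphenyl)-2-methylpent-1-en-3-ol
Conditions: THF, −78 to 0 °C; H2O
Reagents that add atoms: isopropenylmagnesium bromide 9, C=C(C)[Mg]Br
Why: Grignard 1,2-addition brings in C10, C20 and C1, and the racemic carbinol centre is erased in step 6.

Step 6
Reactants: 10 (±)-5-(3-isopropyl-2,4,5-trimethoxyphenyl)-2-methylpent-1-en-3-ol; 11 triethyl orthoacetate
Product: 13 ethyl (E)-7-(3-isopropyl-2,4,5-trimethoxyphenyl)-4-methylhept-4-enoate, via mixed ketene acetal 12 (not isolated)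
Conditions: MeC(OEt)3, EtCO2H (cat.), 140 °C, EtOH distilled off
Reagents that add atoms: triethyl orthoacetate 11, CCOC(C)(OCC)OCC
Why: Johnson–Claisen rearrangement through a chair transition state with the arylethyl group equatorial (an axial group would clash with the ethoxy group) should give the E C5=C10 alkene and add C2 and C3.

Step 7
Reactants: 13 ethyl (E)-7-(3-isopropyl-2,4,5-trimethoxyphenyl)-4-methylhept-4-enoate
Product: 14 (E)-7-(3-isopropyl-2,4,5-trimethoxyphenyl)-4-methylhept-4-en-1-ol
Conditions: LiAlH4, THF, 0 °C
Reagents that add atoms: none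
Why: Hydride reduction of the ester leaves the isolated alkene and the aryl ethers untouched.

Step 8
Reactants: 14 (E)-7-(3-isopropyl-2,4,5-trimethoxyphenyl)-4-methylhept-4-en-1-ol
Product: 15 (E)-7-(3-isopropyl-2,4,5-trimethoxyphenyl)-4-methylhept-4-en-1-yl pivalate
Conditions: t-BuCOCl, Et3N, DMAP (cat.), CH2Cl2, 0 °C to rt
Reagents that add atoms: pivaloyl chloride, CC(C)(C)C(=O)Cl
Why: O-acylation: C3 is carried as a pivalate because a C3 ester or acid would take the C10 cation as a γ-lactone and a free or silylated oxygen would close a tetrahydrofuran, whereas the pivalate carbonyl could reach C10 only through a seven-membered ring.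

Step 9
Reactants: 15 (E)-7-(3-isopropyl-2,4,5-trimethoxyphenyl)-4-methylhept-4-en-1-yl pivalate; 16 acetyl chloride
Product: 18 (±)-3-[(1S*,2R*)-2-acetyl-6-isopropyl-5,7,8-trimethoxy-1-methyl-1,2,3,4-tetrahydronaphthalen-1-yl]propyl pivalate, via tertiary C10 cation 17 (not isolated)
Conditions: AcCl, SnCl4, 2,6-di-tert-butyl-4-methylpyridine, CH2Cl2, −78 to −40 °C; aq. NaHCO3 at low temperature
Reagents that add atoms: acetyl chloride 16, CC(=O)Cl
Why: Proposed new method: AcCl and SnCl4 give an acetylium ion pair that attacks the C5=C10 alkene at its less substituted carbon C5 (C4–C5 bond), and the tertiary charge building up at C10 (17) is taken by arene carbon C9 from the opposite face (C9–C10 bond) before loss of the C9 proton restores the arene. The closest known reaction types are the Darzens–Nenitzescu (Kondakov) acylation of alkenes with an acyl chloride and a Lewis acid, its interrupted form in which an external arene takes the β-acyl cation, and the intermolecular acetal-initiated cation–olefin cyclisation ended by an arene; the union of an external acylium ion with a tethered arene terminator has not been shown. Ring B closes in the 6-endo-trig mode with regard to the alkene, through a chair-like fold of the C6–C7 tether. C5 and C10 are set together by anti addition across the E alkene, which places H-5 trans to the C20 methyl and the acetyl group anti to C9 as in 29; no chiral element is present, so 18 is racemic and the absolute configuration is fixed in steps 10 and 11. The step needs attack on the alkene ahead of Friedel–Crafts acetylation at C9 and ahead of proton-initiated cyclisation: the trisubstituted alkene is the better π-nucleophile because C9 has a single ortho methoxy donor (C11) while the C12 and C14 methoxy groups are meta to it, and the hindered pyridine binds the HCl released so that no Brønsted acid protonates C5. C9 is the only free ring position and the pivalate cannot reach C10 through a small ring, so arene capture has no internal rival other than proton loss to the β,γ-enone.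

Step 10
Reactants: 18 (±)-acetyl tetralin pivalate; 19 (S)-N,S-dimethyl-S-phenylsulfoximine
Product: 21 β-hydroxysulfoximine of the (5R,10S) ketone (sulfur S; both C4 epimers pooled), via lithiated sulfoximine 20 (not isolated)
Conditions: 19, n-BuLi, THF, −78 °C; then 18, −78 °C; AcOH, −78 °C; chromatography on SiO2
Reagents that add atoms: (S)-N,S-dimethyl-S-phenylsulfoximine 19, C[S@@](=O)(=NC)c1ccccc1
Why: First half of the sulfoximine-based ketone methylenation with optical resolution: the lithiated enantiopure sulfoximine should add to the C4 carbonyl at −78 °C faster than it enolises it (any enolisation takes the methyl protons rather than the hindered C5–H, which matters because the like-sized C10 substituents give C5 no thermodynamic bias), so the two enantiomers of 18 become diastereomers that differ next to the polar group and are parted on silica gel; both C4 epimers of the wanted series are pooled because C4 turns planar in step 11, and the series is assigned by X-ray analysis against the known sulfur centre.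

Step 11
Reactants: 21 β-hydroxysulfoximine of the (5R,10S) ketone
Product: 22 3-[(1S,2S)-6-isopropyl-5,7,8-trimethoxy-1-methyl-2-(prop-1-en-2-yl)-1,2,3,4-tetrahydronaphthalen-1-yl]propyl pivalate
Conditions: Al foil amalgamated with HgCl2, THF/H2O/AcOH, rt
Reagents that add atoms: none
Why: Reductive elimination of a β-hydroxysulfoximine (second half of the same method): two-electron cleavage of the C–S bond with loss of the hydroxyl group gives the 1,1-disubstituted alkene regiospecifically under nearly neutral conditions, so C5 and C10 are untouched (the C5 descriptor changes only through the priority rules).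

Step 12
Reactants: 22 isopropenyl tetralin pivalate
Product: 24 3-[(1S,2S)-6-isopropyl-5,7,8-trimethoxy-1-methyl-4-oxo-2-(prop-1-en-2-yl)-1,2,3,4-tetrahydronaphthalen-1-yl]propyl pivalate, via C7 benzylic alcohol 23 (not isolated)
Conditions: DDQ, 1,4-dioxane/H2O, rt
Reagents that add atoms: water, O
Why: Benzylic oxidation by DDQ in aqueous medium, known for methoxy-substituted tetralins: hydride leaves C7 (the only benzylic CH2, para to the C12 OMe and ortho to the C14 OMe), water takes the cation to 23 and a second equivalent of DDQ gives the aryl ketone, while C10 is quaternary, the isopropyl C–H lies in the ring plane between two methoxy groups and the unactivated alkene is no hydride donor.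

Step 13
Reactants: 24 C7 ketone pivalate
Product: 25 (3S,4S)-4-(3-hydroxypropyl)-7-isopropyl-5,6,8-trimethoxy-4-methyl-3-(prop-1-en-2-yl)-3,4-dihydronaphthalen-1(2H)-one
Conditions: KOH, MeOH/H2O, 60 °C; then dilute HCl
Reagents that add atoms: none
Why: Saponification is used because hydride reagents would reduce C7, and it is safe because C5–H is β to the ketone and not acidic, so no stereocentre can epimerise.

Step 14
Reactants: 25 keto alcohol
Product: 27 3-[(1S,2S)-6-isopropyl-5,7,8-trimethoxy-1-methyl-4-oxo-2-(prop-1-en-2-yl)-1,2,3,4-tetrahydronaphthalen-1-yl]propanoic acid, via C3 aldehyde 26 (not isolated)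
Conditions: TEMPO (cat.), PhI(OAc)2, MeCN/H2O, rt
Reagents that add atoms: water, O
Why: Oxoammonium-catalysed oxidation of a primary alcohol through the aldehyde hydrate to the acid spares the alkene and the arene, which the C7 carbonyl now deactivates.

Step 15
Reactants: 27 trimethyl ether keto acid
Product: 28 3-[(1S,2S)-6-isopropyl-7-methoxy-1-methyl-4,5,8-trioxo-2-(prop-1-en-2-yl)-1,2,3,4,5,8-hexahydronaphthalen-1-yl]propanoic acid
Conditions: (NH4)2Ce(NO3)6, MeCN/H2O, 0 °C, short contact
Reagents that add atoms: water, O
Why: Oxidative demethylation of a 1,4-dimethoxyarene by tetravalent cerium: only C11 and C14 are para to each other, so two one-electron oxidations and addition of water at these carbons expel two molecules of methanol and give the 11,14-para-quinone, with the C12 OMe kept as a vinylogous ester and the isolated alkene and the acid tolerated as in prenylated quinone syntheses.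

Step 16
Reactants: 28 11,14-quinone acid
Product: 29 3-[(1S,2S)-5,8-dihydroxy-6-isopropyl-7-methoxy-1-methyl-4-oxo-2-(prop-1-en-2-yl)-1,2,3,4-tetrahydronaphthalen-1-yl]propanoic acid (CNP0249049.1)
Conditions: Na2S2O4, EtOAc/H2O, rt, under Ar
Reagents that add atoms: none
Why: Dithionite reduction of a quinone to the hydroquinone: the acyl-substituted hydroquinone is held by the C14–OH to C7=O hydrogen bond and resists reoxidation, and no stereocentre is touched.

## Compound list

1 | 1,2,4-trimethoxybenzene | COc1ccc(OC)c(OC)c1 | starting material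
2 | acetone | CC(C)=O | starting material
3 | 2,3,6-trimethoxyphenyllithium | [Li]c1c(OC)ccc(OC)c1OC | intermediate
4 | 2-(2,3,6-trimethoxyphenyl)propan-2-ol | CC(C)(O)c1c(OC)ccc(OC)c1OC | intermediate
5 | 3-isopropyl-1,2,4-trimethoxybenzene | CC(C)c1c(OC)ccc(OC)c1OC | intermediate
6 | 1-iodo-3-isopropyl-2,4,5-trimethoxybenzene | CC(C)c1c(OC)c(I)cc(OC)c1OC | intermediate
7 | allyl alcohol | C=CCO | starting material
8 | 3-(3-isopropyl-2,4,5-trimethoxyphenyl)propanal | O=CCCc1cc(OC)c(OC)c(C(C)C)c1OC | intermediate
9 | isopropenylmagnesium bromide | C=C(C)[Mg]Br | starting material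
10 | (±)-5-(3-isopropyl-2,4,5-trimethoxyphenyl)-2-methylpent-1-en-3-ol | C=C(C)C(O)CCc1cc(OC)c(OC)c(C(C)C)c1OC | intermediate
11 | triethyl orthoacetate | CCOC(C)(OCC)OCC | starting material
12 | mixed ketene acetal (1-ethoxyvinyl ether of 10) | C=C(OCC)OC(CCc1cc(OC)c(OC)c(C(C)C)c1OC)C(C)=C | intermediate
13 | ethyl (E)-7-(3-isopropyl-2,4,5-trimethoxyphenyl)-4-methylhept-4-enoate | CCOC(=O)CC/C(C)=C/CCc1cc(OC)c(OC)c(C(C)C)c1OC | intermediate
14 | (E)-7-(3-isopropyl-2,4,5-trimethoxyphenyl)-4-methylhept-4-en-1-ol | OCCC/C(C)=C/CCc1cc(OC)c(OC)c(C(C)C)c1OC | intermediate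
15 | (E)-7-(3-isopropyl-2,4,5-trimethoxyphenyl)-4-methylhept-4-en-1-yl pivalate | CC(C)(C)C(=O)OCCC/C(C)=C/CCc1cc(OC)c(OC)c(C(C)C)c1OC | intermediate
16 | acetyl chloride | CC(=O)Cl | starting material
17 | tertiary C10 cation with acetyl on C5 (racemic, one enantiomer drawn) | CC(=O)[C@H](CCc1cc(OC)c(OC)c(C(C)C)c1OC)[C+](C)CCCOC(=O)C(C)(C)C | intermediate
18 | (±)-acetyl tetralin pivalate, 5R*,10S* (racemic, the enantiomer carried on is drawn) | CC(=O)[C@@H]1CCc2c(OC)c(C(C)C)c(OC)c(OC)c2[C@@]1(C)CCCOC(=O)C(C)(C)C | intermediate
19 | (S)-N,S-dimethyl-S-phenylsulfoximine | C[S@@](=O)(=NC)c1ccccc1 | starting material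
20 | (S)-S-(lithiomethyl)-N-methyl-S-phenylsulfoximine | [Li]C[S@@](=O)(=NC)c1ccccc1 | intermediate
21 | β-hydroxysulfoximine, 5R,10S, sulfur S, C4 epimers | CC(O)(C[S@@](=O)(=NC)c1ccccc1)[C@@H]1CCc2c(OC)c(C(C)C)c(OC)c(OC)c2[C@@]1(C)CCCOC(=O)C(C)(C)C | intermediate
22 | isopropenyl tetralin pivalate, 5S,10S | C=C(C)[C@@H]1CCc2c(OC)c(C(C)C)c(OC)c(OC)c2[C@@]1(C)CCCOC(=O)C(C)(C)C | intermediate
23 | C7 benzylic alcohol of 22 (C7 epimers) | C=C(C)[C@@H]1CC(O)c2c(OC)c(C(C)C)c(OC)c(OC)c2[C@@]1(C)CCCOC(=O)C(C)(C)C | intermediate
24 | C7 ketone pivalate, 5S,10S | C=C(C)[C@@H]1CC(=O)c2c(OC)c(C(C)C)c(OC)c(OC)c2[C@@]1(C)CCCOC(=O)C(C)(C)C | intermediate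
25 | C7 ketone C3 alcohol, 5S,10S | C=C(C)[C@@H]1CC(=O)c2c(OC)c(C(C)C)c(OC)c(OC)c2[C@@]1(C)CCCO | intermediate
26 | C7 ketone C3 aldehyde, 5S,10S | C=C(C)[C@@H]1CC(=O)c2c(OC)c(C(C)C)c(OC)c(OC)c2[C@@]1(C)CCC=O | intermediate
27 | trimethyl ether keto acid, 5S,10S | C=C(C)[C@@H]1CC(=O)c2c(OC)c(C(C)C)c(OC)c(OC)c2[C@@]1(C)CCC(=O)O | intermediate
28 | 11,14-quinone keto acid, 5S,10S | C=C(C)[C@@H]1CC(=O)C2=C(C(=O)C(OC)=C(C(C)C)C2=O)[C@@]1(C)CCC(=O)O | intermediate
29 | CNP0249049.1, 5S,10S | C=C(C)[C@@H]1CC(=O)c2c(O)c(C(C)C)c(OC)c(O)c2[C@@]1(C)CCC(=O)O | target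

## Step count and risks

Total step count: 16. Longest linear sequence: 16 (1 to 29).

**Step 9 (key step).**
Three things may go wrong:
- Proton loss from the C10 cation, or an ene-type hydrogen shift to the acyl oxygen, may outrun arene capture.
- The ring may be acetylated at C9 before the alkene reacts.
- Reversible chloride capture may give a long-lived cation in which rotation about C5–C10 erodes the C5/C10 relation.

The fallback uses a known reaction type, the intermolecular acetal-initiated cation–olefin cyclisation ended by an arene. It sets out from 15 and comes back at 18. Compound 15 is treated with 1,1-bis(benzyloxy)ethane and SnCl4 in CH2Cl2 at −78 °C. The O-benzyl oxocarbenium ion takes the place of the acylium ion, forms the same C4–C5 and C9–C10 bonds by the same anti addition, and gives the racemic C4 benzyl ether F1 as C4 epimers. Hydrogenolysis (H2, Pd/C, EtOAc) gives the racemic C4 alcohol F2. Dess–Martin periodinane in CH2Cl2 removes the C4 centre and gives 18.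

**Step 10.**
The hindered methyl ketone may be enolised instead of attacked. Alternatively, up to four diastereomers may form that cannot be sorted into the two series on silica gel.

The fallback avoids all basic reagents. It sets out from 18 and comes back at 22.
- Corey–Bakshi–Shibata reduction of racemic 18 uses (S)-1-methyl-3,3-diphenylhexahydropyrrolo[1,2-c][1,3,2]oxazaborole and BH3·SMe2 in THF at −20 °C.
- Hydride is delivered under reagent control to the same carbonyl face in both enantiomers.
- The products are the (4R,5R,10S) alcohol F3 and its diastereomer, the (4R,5S,10R) alcohol F4, which differ at adjacent centres and are separated by chromatography.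
- Dess–Martin oxidation of F3 returns 18 as the single (5R,10S) enantiomer.
- Lombardo methylenation (Zn, CH2Br2, TiCl4, THF/CH2Cl2, 0 °C to rt), which is non-basic and spares esters, gives 22.

**Step 12.**
The C7 cation may lose a C6 proton to give a styrene instead of taking water. Hydride abstraction may be slow because all three methoxy groups are twisted out of the ring plane. The isopropenyl group may be attacked.

The fallback is the classical protection of an alkene as its dibromide during a chromium oxidation. It sets out from 22 and comes back at 24. One equivalent of Br2 in CH2Cl2 at −78 °C adds to the only alkene, since the ring has no free position, and gives the dibromide F5. CrO3 in aqueous AcOH at rt oxidises C7, as is usual for abietane aryl ethers, and gives the keto dibromide F6. Zn dust in AcOH/Et2O at 0 °C restores the isopropenyl group and gives 24.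

## Further compounds

F1 | step 9 | racemic C4 benzyl ether, C5/C10 relative configuration as in 18, C4 epimers | CC(OCc1ccccc1)[C@@H]1CCc2c(OC)c(C(C)C)c(OC)c(OC)c2[C@@]1(C)CCCOC(=O)C(C)(C)C
F2 | step 9 | racemic C4 alcohol, C5/C10 relative configuration as in 18, C4 epimers | CC(O)[C@@H]1CCc2c(OC)c(C(C)C)c(OC)c(OC)c2[C@@]1(C)CCCOC(=O)C(C)(C)C
F3 | step 10 | (4R,5R,10S) alcohol | C[C@@H](O)[C@@H]1CCc2c(OC)c(C(C)C)c(OC)c(OC)c2[C@@]1(C)CCCOC(=O)C(C)(C)C
F4 | step 10 | (4R,5S,10R) alcohol | C[C@@H](O)[C@H]1CCc2c(OC)c(C(C)C)c(OC)c(OC)c2[C@]1(C)CCCOC(=O)C(C)(C)C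
F5 | step 12 | dibromide of 22, C5 and C10 as in 22, C4 epimers | CC(Br)(CBr)[C@@H]1CCc2c(OC)c(C(C)C)c(OC)c(OC)c2[C@@]1(C)CCCOC(=O)C(C)(C)C
F6 | step 12 | C7 keto dibromide, C5 and C10 as in 22, C4 epimers | CC(Br)(CBr)[C@@H]1CC(=O)c2c(OC)c(C(C)C)c(OC)c(OC)c2[C@@]1(C)CCCOC(=O)C(C)(C)C
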